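I decided to follow the second end groups through elm: at 0.900 equiv per first end group they are the limiting reagent, so each one lost is a link lost.

| flask | first end groups | second end groups | third end groups | remark | time |
|---|---|---|---|---|---|
| grey | 41 mM | 0.90 equiv | 0.25 equiv | run made earlier |  |
| green | 41 mM | 1.3 equiv | 0.25 equiv | run made earlier |  |
| red | 41 mM | 2 equiv | 0.25 equiv | run made earlier |  |
| amber | 41 mM | 0.90 equiv | 0.12 equiv | run made earlier |  |
| elm | 41 mM (fed, over 12 min) | 0.900 equiv | 0.250 equiv | all else is in the flask from the start; the feed brings no volume worth counting | 20 min |
| larch | 41 mM | 0.900 equiv | 0.250 equiv | everything together at the start | 20 min |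
| ash | 41 mM | 0.900 equiv | 0.250 equiv (fed, over 12 min) | all else is in the flask from the start; the feed brings no volume worth counting | 20 min |
| oak | 41 mM | 0.900 equiv | 0.250 equiv (fed, over 3.0 min) | all else is in the flask from the start; the feed brings no volume worth counting | 20 min |

| run | time / min | links / % | first end groups / % |
|---|---|---|---|
| grey | 1.50 | 70.6 | 26.2 |
| grey | 2.50 | 73.2 | 17.1 |
| grey | 4.00 | 76.5 | 13.5 |
| grey | 8.00 | 74.6 | 10.2 |
| grey | 12.0 | 71.4 | 7.0 |
| grey | 20.0 | 70.6 | 5.5 |
| green | 2.00 | 88.5 | 4.6 |
| green | 3.00 | 91.5 | 4.1 |
| green | 5.00 | 95.0 | 0.8 |
| green | 8.00 | 94.7 | 1.8 |
| green | 15.0 | 93.2 | 0.4 |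
| green | 25.0 | 92.5 | 0 |
| red | 2.00 | 96.0 | 2.3 |
| red | 3.00 | 95.8 | 2.2 |
| red | 5.00 | 97.2 | 0.6 |
| red | 8.00 | 98.2 | 0.5 |
| red | 15.0 | 98.6 | 1.8 |
| red | 25.0 | 98.3 | 0 |
| amber | 2.00 | 73.0 | 21.3 |
| amber | 4.00 | 75.9 | 13.1 |
| amber | 6.00 | 78.5 | 10.8 |
| amber | 12.0 | 77.4 | 6.9 |
| amber | 25.0 | 73.6 | 3.3 |

(each reading ± 1 percentage point)

* the flask that comes out highest in amount of links, in percent of the first end groups charged, or "all alike" when all lie within 1.5 percentage points (elm / larch / ash / oak / all alike)
* links at the end, in percent of the first end groups charged, elm
* links at the end, in percent of the first end groups charged, larch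
* links at the end, in percent of the first end groups charged, ash
* links at the end, in percent of the first end groups charged, oak



First, how fast do second end groups meet first end groups? The first grey reading, put into the second-order law for the two charges, gave me 1.02 /M/s. At the charge, that is a half-life of 0.308 min for first end groups.

Second, what do third end groups take? I assumed that each side product joins a link to a first end group. A balance over both end groups then left 7.45% of the charge unaccounted for in grey and 4.85% in amber. Scaling that difference with the third end groups, they took about 5.00% in grey, a rough figure given the scatter of 1 percentage point.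

Third, how fast is that? Grey's links peaked near 4.00 min. Dividing the take by the exposure to c(second end groups) up to then gave 11.1 min. This is the capping half-life, the half-life of second end groups against third end groups at their charge with no first end groups about.

In a batch, capping is 36.0 times slower than linking. In elm, though, the feed brings 3.42 mM/min while capping starts at 2.31 mM/min, which is less than the feed but close to it. Solving that race, my reckoning put the stock of second end groups at zero at 8.25 min, inside the feed. That put elm's links near 68.8% before any attack on them. I read larch as grey, 70.6%, and reckoned ash at 75.6%, with capping's take handed back.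

The forecast differed on elm: 78% for elm, 71% for larch, 74% for ash, 72% for oak, with elm highest, on the ground that “Elm keeps first end groups scarce”.

The flasks gave 47.2% for elm, 70.1% for larch, 75.8% for ash and 73.9% for oak, so ash came highest.

    second end groups + third end groups → links of the second sort (k = 0.135 /M/s)
    first end groups + links → side product (k = 0.0310 /M/s)
    second end groups → decomposed reagent (k = 4.69 × 10⁻⁴ /s)
    first end groups + second end groups → links (k = 1.07 /M/s)

In elm the feed of 12 min ran longer than my reckoned capping half-life of 11.1 min, and capping came early: it had done half of its turnover by 1.69 min, against 4.58 min for linking. Elm ended with 7.34 mM of links of the second sort, ash with 0.492 mM. Removing the capping step narrows the gap between ash and elm from 29 points to 12 points, the largest single effect.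

In the neighbour with 3.60 equiv, the same race formula finds no zero inside the feed: its zero falls at 20.9 min, past the feed's end, a figure that says only that the stock outlasts the feed. That flask still held 34.1% of its own charge of second end groups at 20.0 min and gives 98.6% links.

(All runs come from a simulation for an exercise; scatter was added.)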